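**Retrosynthetic overview**
1. Target 23 ← tris-silyl ether 22 ← Suzuki coupling at the central diene bond between alkenylboronate 10 (tetrahydrofuran half) and chlorovinyl isocoumarin 21.
2. Tetrahydrofuran ring: oxidative ring contraction (1,2-shift of the ring oxygen) of the 4,6-dideoxy glycal 7 to aldehyde 9; this key step sets C2 of the tetrahydrofuran.
3. Glycal 7 ← lactol 3, made from three molecules of acetaldehyde 1 by an aldolase tandem aldol (through (R)-3-hydroxybutanal 2) that sets both carbinol centres.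
4. Isocoumarin lactone ring: one-pot ortho-C–H alkynylation/6-endo lactonization of acid 15 (from resorcinol 11) with bromoenyne 19 (from (E)-1,2-dichloroethene 16 and ethynyltrimethylsilane 17).
5. Ring order: pyranose (step 1) → contracted to the tetrahydrofuran (step 4); benzene ring bought in; lactone ring closed last on the aromatic half (step 11).

Assumption: the hemiacetal carbon of 3, 4, 5, 6, 8 and F5 is an anomeric mixture and is written without configuration; all other stereocentres are specified.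

**Route**

Step 1
Reactants: 1 acetaldehyde
Product: 3 (4R,6R)-6-methyltetrahydro-2H-pyran-2,4-diol, via (R)-3-hydroxybutanal 2 (not isolated)
Conditions: DERA (2-deoxy-D-ribose-5-phosphate aldolase, acetaldehyde-tolerant E. coli variant), triethanolamine buffer pH 7.5, acetaldehyde (3 equiv in all, slow feed), 25 °C
Reagents that add atoms: acetaldehyde (first donor), CC=O; acetaldehyde (second donor), O=CC
Why: Enzymatic tandem aldol addition: the enzyme-bound enamine of a first donor acetaldehyde adds to acetaldehyde to give (R)-3-hydroxybutanal 2, which the aldolase takes up again as acceptor for a second donor with the same facial sense, so both carbinol centres are set (3R,5R in the open chain, a syn-1,3-diol) and the product leaves the equilibrium as the pyranose lactol.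

Step 2
Reactants: 3 (4R,6R)-6-methyltetrahydro-2H-pyran-2,4-diol
Product: 5 (4R,6R)-6-methyl-4-(triisopropylsilyloxy)tetrahydro-2H-pyran-2-ol, via bis-silyl ether 4 (not isolated)
Conditions: TIPSOTf (2.3 equiv), 2,6-lutidine, CH2Cl2, −78 → 0 °C; then AcOH/THF/H2O (3:1:1), 25 °C
Reagents that add atoms: triisopropylsilyl trifluoromethanesulfonate, CC(C)[Si](OS(=O)(=O)C(F)(F)F)(C(C)C)C(C)C
Why: Silyl ether protection followed by selective hydrolysis of the much more labile anomeric silyl acetal leaves a non-participating silyl ether on O4 only; no stereocentre is touched.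

Step 3
Reactants: 5 (4R,6R)-6-methyl-4-(triisopropylsilyloxy)tetrahydro-2H-pyran-2-ol
Product: 7 (2R,4R)-2-methyl-4-(triisopropylsilyloxy)-3,4-dihydro-2H-pyran, via anomeric mesylate 6 (not isolated)
Conditions: MsCl (1.5 equiv), Et3N (4 equiv), CH2Cl2, −40 → 40 °C
Reagents that add atoms: none
Why: Lactol dehydration to a glycal: the 2-deoxy glycosyl mesylate ionizes and loses the adjacent proton; the two stereocentres are untouched and the silyloxy and methyl groups stay trans.

Step 4
Reactants: 7 (2R,4R)-2-methyl-4-(triisopropylsilyloxy)-3,4-dihydro-2H-pyran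
Product: 9 (2R,3R,5R)-5-methyl-3-(triisopropylsilyloxy)tetrahydrofuran-2-carbaldehyde, via iodane adduct 8 (not isolated)
Conditions: PhI(OH)OTs (1.2 equiv), MeCN/H2O (9:1), −20 → 0 °C
Reagents that add atoms: water, O
Why: Oxidative ring contraction of a glycal with a hypervalent (trivalent) iodine reagent: the iodane adds to C5 of the enol ether anti to the pseudo-axial silyloxy group while water adds to C6, and from the chair with an equatorial C–I bond the antiperiplanar ring oxygen shifts from C6 to C5 with inversion and loss of PhI, so the new C2 centre carries the formyl group trans to the silyloxy group and cis to the methyl group (2R).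

Step 5
Reactants: 9 (2R,3R,5R)-5-methyl-3-(triisopropylsilyloxy)tetrahydrofuran-2-carbaldehyde
Product: 10 2-[(E)-2-[(2S,3R,5R)-5-methyl-3-(triisopropylsilyloxy)tetrahydrofuran-2-yl]ethenyl]-4,4,5,5-tetramethyl-1,3,2-dioxaborolane
Conditions: CrCl2 (8 equiv), Cl2CHBpin (2 equiv), LiI (4 equiv), THF, 25 °C
Reagents that add atoms: 2-(dichloromethyl)-4,4,5,5-tetramethyl-1,3,2-dioxaborolane, ClC(Cl)B1OC(C)(C)C(C)(C)O1
Why: Takai–Utimoto olefination: the geminal dichromium species adds to the aldehyde and eliminates to the E-alkenylboronate under non-basic conditions, so the epimerizable α-alkoxy centre and the β-silyloxy group survive.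

Step 6
Reactants: 11 resorcinol
Product: 12 2,4-dihydroxybenzoic acid
Conditions: KHCO3 (5 equiv), H2O, CO2 (1 atm), 100 °C; then HCl
Reagents that add atoms: carbon dioxide, O=C=O
Why: Kolbe–Schmitt carboxylation of the resorcinol anion occurs ortho to one hydroxyl and para to the other.

Step 7
Reactants: 12 2,4-dihydroxybenzoic acid
Product: 13 5-chloro-2,4-dihydroxybenzoic acid
Conditions: SO2Cl2 (1.05 equiv), Et2O, 0 → 25 °C
Reagents that add atoms: sulfuryl chloride, O=S(=O)(Cl)Cl
Why: Electrophilic aromatic chlorination goes to C5, para to the chelated 2-hydroxyl and ortho to the 4-hydroxyl, rather than to the more hindered position between the two hydroxyls.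

Step 8
Reactants: 13 5-chloro-2,4-dihydroxybenzoic acid
Product: 15 5-chloro-2,4-bis(triisopropylsilyloxy)benzoic acid, via tris-silyl compound 14 (not isolated)
Conditions: TIPSOTf (3.3 equiv), 2,6-lutidine, CH2Cl2, 0 → 25 °C; then THF/1 M aqueous citric acid, 25 °C
Reagents that add atoms: triisopropylsilyl trifluoromethanesulfonate, CC(C)[Si](OS(=O)(=O)C(F)(F)F)(C(C)C)C(C)C
Why: Exhaustive silylation followed by selective hydrolysis of the labile silyl ester gives the free acid with both phenols masked as fluoride-cleavable ethers.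

Step 9
Reactants: 16 (E)-1,2-dichloroethene (5 equiv); 17 ethynyltrimethylsilane
Product: 18 [(E)-4-chlorobut-3-en-1-yn-1-yl]trimethylsilane
Conditions: Pd(PPh3)4 (5 mol%), CuI (10 mol%), n-BuNH2 (2 equiv), Et2O, 20 °C
Reagents that add atoms: none
Why: Sonogashira coupling; the excess of dichloroethene ensures mono-coupling, and the E geometry of the remaining chloroalkene is retained.

Step 10
Reactants: 18 [(E)-4-chlorobut-3-en-1-yn-1-yl]trimethylsilane
Product: 19 (E)-1-bromo-4-chlorobut-3-en-1-yne
Conditions: NBS (1.1 equiv), AgNO3 (10 mol%), acetone, 20 °C, dark; used as a solution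
Reagents that add atoms: N-bromosuccinimide, O=C1CCC(=O)N1Br
Why: Silver-catalysed bromodesilylation of an alkynylsilane gives the 1-bromoalkyne without touching the chloroalkene.

Step 11
Reactants: 15 5-chloro-2,4-bis(triisopropylsilyloxy)benzoic acid; 19 (E)-1-bromo-4-chlorobut-3-en-1-yne
Product: 21 5-chloro-3-[(E)-2-chloroethenyl]-6,8-bis(triisopropylsilyloxy)-1H-isochromen-1-one, via alkynyl acid 20 (not isolated)
Conditions: [(C5Me5)RhCl2]2 (2.5 mol%), AgSbF6 (10 mol%), Ag2CO3 (0.55 equiv), 1,2-dichloroethane, 40 °C; then TfOH (30 mol%), 40 °C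
Reagents that add atoms: none
Why: Proposed new method: carboxylate-assisted concerted metalation–deprotonation by cationic trivalent rhodium at the only free ortho C–H, insertion of the bromoalkyne with the aryl group adding to the bromine-bearing carbon, and β-bromide elimination (silver takes up the bromide) give alkynyl acid 20, whose alkyne is then activated by the added acid and captured by the carboxyl oxygen at the distal carbon (6-endo-dig, favoured because the chlorovinyl group stabilises the developing positive charge there while the two silyloxy groups, both meta to the alkyne, cannot stabilise the benzylic alternative) to close the lactone ring; the closest known reactions are the carboxylate-directed ortho-C–H alkynylation of benzoic acids with silyl-substituted bromoalkynes under rhodium, iridium or ruthenium catalysis and the acid-promoted 6-endo-dig cyclization of 2-alkynylbenzoic acids to isocoumarins, whereas a one-pot annulation with a conjugated, non-silyl 1-bromoenyne has not been shown.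

Step 12
Reactants: 21 5-chloro-3-[(E)-2-chloroethenyl]-6,8-bis(triisopropylsilyloxy)-1H-isochromen-1-one; 10 2-[(E)-2-[(2S,3R,5R)-5-methyl-3-(triisopropylsilyloxy)tetrahydrofuran-2-yl]ethenyl]-4,4,5,5-tetramethyl-1,3,2-dioxaborolane
Product: 22 5-chloro-3-[(1E,3E)-4-[(2S,3R,5R)-5-methyl-3-(triisopropylsilyloxy)tetrahydrofuran-2-yl]buta-1,3-dien-1-yl]-6,8-bis(triisopropylsilyloxy)-1H-isochromen-1-one
Conditions: Pd(OAc)2 (5 mol%), SPhos (10 mol%), K3PO4 (3 equiv), THF/H2O (10:1), 45 °C
Reagents that add atoms: none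
Why: Suzuki–Miyaura coupling of an alkenyl chloride (activated by conjugation to the isocoumarin) with an alkenylboronate proceeds with retention at both alkenes and gives the (E,E)-diene.

Step 13
Reactants: 22 5-chloro-3-[(1E,3E)-4-[(2S,3R,5R)-5-methyl-3-(triisopropylsilyloxy)tetrahydrofuran-2-yl]buta-1,3-dien-1-yl]-6,8-bis(triisopropylsilyloxy)-1H-isochromen-1-one
Product: 23 5-chloro-6,8-dihydroxy-3-[(1E,3E)-4-[(2S,3R,5R)-3-hydroxy-5-methyltetrahydrofuran-2-yl]buta-1,3-dien-1-yl]-1H-isochromen-1-one
Conditions: Bu4NF (5 equiv), AcOH (5 equiv), THF, 0 → 25 °C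
Reagents that add atoms: none
Why: Fluoride-mediated silyl ether cleavage removes the two aryl and one alkyl silyl groups; the acetic acid buffer protects the lactone and the dienyl ether, and no stereocentre is affected.

**Compound list**

1 | acetaldehyde | CC=O | starting material
2 | (R)-3-hydroxybutanal | C[C@@H](O)CC=O | intermediate
3 | (4R,6R)-6-methyltetrahydro-2H-pyran-2,4-diol (2,4,6-trideoxy-D-erythro-hexopyranose) | C[C@@H]1C[C@@H](O)CC(O)O1 | intermediate
4 | triisopropyl{[(4R,6R)-6-methyl-4-(triisopropylsilyloxy)tetrahydro-2H-pyran-2-yl]oxy}silane | C[C@@H]1C[C@@H](O[Si](C(C)C)(C(C)C)C(C)C)CC(O[Si](C(C)C)(C(C)C)C(C)C)O1 | intermediate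
5 | (4R,6R)-6-methyl-4-(triisopropylsilyloxy)tetrahydro-2H-pyran-2-ol | C[C@@H]1C[C@@H](O[Si](C(C)C)(C(C)C)C(C)C)CC(O)O1 | intermediate
6 | (4R,6R)-6-methyl-4-(triisopropylsilyloxy)tetrahydro-2H-pyran-2-yl methanesulfonate | C[C@@H]1C[C@@H](O[Si](C(C)C)(C(C)C)C(C)C)CC(OS(C)(=O)=O)O1 | intermediate
7 | (2R,4R)-2-methyl-4-(triisopropylsilyloxy)-3,4-dihydro-2H-pyran | C[C@@H]1C[C@@H](O[Si](C(C)C)(C(C)C)C(C)C)C=CO1 | intermediate
8 | [(3S,4R,6R)-2-hydroxy-6-methyl-4-(triisopropylsilyloxy)tetrahydro-2H-pyran-3-yl](phenyl)-λ3-iodanyl 4-methylbenzenesulfonate | C[C@@H]1C[C@@H](O[Si](C(C)C)(C(C)C)C(C)C)[C@H](I(c2ccccc2)OS(=O)(=O)c2ccc(C)cc2)C(O)O1 | intermediate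
9 | (2R,3R,5R)-5-methyl-3-(triisopropylsilyloxy)tetrahydrofuran-2-carbaldehyde | C[C@@H]1C[C@@H](O[Si](C(C)C)(C(C)C)C(C)C)[C@H](C=O)O1 | intermediate
10 | 2-[(E)-2-[(2S,3R,5R)-5-methyl-3-(triisopropylsilyloxy)tetrahydrofuran-2-yl]ethenyl]-4,4,5,5-tetramethyl-1,3,2-dioxaborolane | C[C@@H]1C[C@@H](O[Si](C(C)C)(C(C)C)C(C)C)[C@H](/C=C/B2OC(C)(C)C(C)(C)O2)O1 | intermediate
11 | resorcinol (benzene-1,3-diol) | Oc1cccc(O)c1 | starting material
12 | 2,4-dihydroxybenzoic acid | OC(=O)c1ccc(O)cc1O | intermediate
13 | 5-chloro-2,4-dihydroxybenzoic acid | OC(=O)c1cc(Cl)c(O)cc1O | intermediate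
14 | triisopropylsilyl 5-chloro-2,4-bis(triisopropylsilyloxy)benzoate | CC(C)[Si](OC(=O)c1cc(Cl)c(O[Si](C(C)C)(C(C)C)C(C)C)cc1O[Si](C(C)C)(C(C)C)C(C)C)(C(C)C)C(C)C | intermediate
15 | 5-chloro-2,4-bis(triisopropylsilyloxy)benzoic acid | OC(=O)c1cc(Cl)c(O[Si](C(C)C)(C(C)C)C(C)C)cc1O[Si](C(C)C)(C(C)C)C(C)C | intermediate
16 | (E)-1,2-dichloroethene | Cl/C=C/Cl | starting material
17 | ethynyltrimethylsilane | C[Si](C)(C)C#C | starting material
18 | [(E)-4-chlorobut-3-en-1-yn-1-yl]trimethylsilane | C[Si](C)(C)C#C/C=C/Cl | intermediate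
19 | (E)-1-bromo-4-chlorobut-3-en-1-yne | BrC#C/C=C/Cl | intermediate
20 | 3-chloro-2-[(E)-4-chlorobut-3-en-1-yn-1-yl]-4,6-bis(triisopropylsilyloxy)benzoic acid | OC(=O)c1c(C#C/C=C/Cl)c(Cl)c(O[Si](C(C)C)(C(C)C)C(C)C)cc1O[Si](C(C)C)(C(C)C)C(C)C | intermediate
21 | 5-chloro-3-[(E)-2-chloroethenyl]-6,8-bis(triisopropylsilyloxy)-1H-isochromen-1-one | Cl/C=C/c1cc2c(Cl)c(O[Si](C(C)C)(C(C)C)C(C)C)cc(O[Si](C(C)C)(C(C)C)C(C)C)c2c(=O)o1 | intermediate
22 | 5-chloro-3-[(1E,3E)-4-[(2S,3R,5R)-5-methyl-3-(triisopropylsilyloxy)tetrahydrofuran-2-yl]buta-1,3-dien-1-yl]-6,8-bis(triisopropylsilyloxy)-1H-isochromen-1-one | C[C@@H]1C[C@@H](O[Si](C(C)C)(C(C)C)C(C)C)[C@H](/C=C/C=C/c2cc3c(Cl)c(O[Si](C(C)C)(C(C)C)C(C)C)cc(O[Si](C(C)C)(C(C)C)C(C)C)c3c(=O)o2)O1 | intermediate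
23 | 5-chloro-6,8-dihydroxy-3-[(1E,3E)-4-[(2S,3R,5R)-3-hydroxy-5-methyltetrahydrofuran-2-yl]buta-1,3-dien-1-yl]-1H-isochromen-1-one | C[C@@H]1C[C@@H](O)[C@H](/C=C/C=C/c2cc3c(Cl)c(O)cc(O)c3c(=O)o2)O1 | target

**Step count and risks**

Total steps: 13. Longest linear sequence: 7 steps (1, 2, 3, 4, 5, 12, 13).

The three steps most likely to fail:

Step 11 (the proposed new annulation). The C–H bond is flanked by chlorine, the small bromoenyne may oligomerize, and the acid 20 could close in the 5-exo mode to a phthalide before the acid is added. The fallback uses known chemistry, sets out from acid 15 and comes back at isocoumarin 21. Carboxylate-directed ortho-lithiation of 15 (s-BuLi/TMEDA, THF, −78 °C) and quenching with I2 gives 3-chloro-2-iodo-4,6-bis(triisopropylsilyloxy)benzoic acid F1. TMSCHN2 converts it into methyl 3-chloro-2-iodo-4,6-bis(triisopropylsilyloxy)benzoate F2. Silane 18 is desilylated (K2CO3, MeOH) to (E)-1-chlorobut-1-en-3-yne F3, and Sonogashira coupling of F2 with F3 (Pd(PPh3)2Cl2, CuI, Et3N, 25 °C) gives methyl 3-chloro-2-[(E)-4-chlorobut-3-en-1-yn-1-yl]-4,6-bis(triisopropylsilyloxy)benzoate F4. Acid-promoted 6-endo-dig cyclization of this 2-alkynylbenzoate (Cu(OTf)2 cat., CF3CO2H, wet 1,2-dichloroethane, 60 °C) then gives 21 with loss of the methyl group.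

Step 4 (ring contraction). In this glycal the silyloxy and methyl groups are trans, so the chair that places the C–I bond antiperiplanar to the ring C–O bond carries an axial methyl group. Hydration of the enol ether or attack of water on the iodane may then compete with the oxygen shift. The fallback sets out from glycal 7 and comes back at aldehyde 9, reaching the same ring contraction stepwise through the open chain. NIS in MeCN/H2O at 0 °C adds iodine anti to the silyloxy group and gives (3S,4R,6R)-3-iodo-6-methyl-4-(triisopropylsilyloxy)tetrahydro-2H-pyran-2-ol F5. Ag2CO3 in MeCN at 40 °C then lets the hydroxyl on the methyl-bearing carbon of the ring-opened α-iodo aldehyde displace iodide (intramolecular SN2 with inversion), which gives 9 with the same configuration and has no conformational requirement.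

Step 5 (Takai–Utimoto olefination). Aldehyde 9 is α-alkoxy and β-silyloxy, so it can epimerize or eliminate, and the reaction needs a large excess of CrCl2. The fallback sets out from aldehyde 9 and comes back at boronate 10. Ohira–Bestmann homologation (dimethyl (1-diazo-2-oxopropyl)phosphonate, K2CO3, MeOH, 0 °C) gives (2S,3R,5R)-2-ethynyl-5-methyl-3-(triisopropylsilyloxy)tetrahydrofuran F6. Any epimerization at this stage runs toward the wanted, more stable 2,3-trans isomer. Hydroboration of F6 with pinacolborane catalysed by Cp2Zr(H)Cl (10 mol%, Et3N 10 mol%, 40 °C) then gives the E-alkenylboronate 10.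

Further compounds
F1 | step 11 | 3-chloro-2-iodo-4,6-bis(triisopropylsilyloxy)benzoic acid | OC(=O)c1c(I)c(Cl)c(O[Si](C(C)C)(C(C)C)C(C)C)cc1O[Si](C(C)C)(C(C)C)C(C)C
F2 | step 11 | methyl 3-chloro-2-iodo-4,6-bis(triisopropylsilyloxy)benzoate | COC(=O)c1c(I)c(Cl)c(O[Si](C(C)C)(C(C)C)C(C)C)cc1O[Si](C(C)C)(C(C)C)C(C)C
F3 | step 11 | (E)-1-chlorobut-1-en-3-yne | C#C/C=C/Cl
F4 | step 11 | methyl 3-chloro-2-[(E)-4-chlorobut-3-en-1-yn-1-yl]-4,6-bis(triisopropylsilyloxy)benzoate | COC(=O)c1c(C#C/C=C/Cl)c(Cl)c(O[Si](C(C)C)(C(C)C)C(C)C)cc1O[Si](C(C)C)(C(C)C)C(C)C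
F5 | step 4 | (3S,4R,6R)-3-iodo-6-methyl-4-(triisopropylsilyloxy)tetrahydro-2H-pyran-2-ol | C[C@@H]1C[C@@H](O[Si](C(C)C)(C(C)C)C(C)C)[C@H](I)C(O)O1
F6 | step 5 | (2S,3R,5R)-2-ethynyl-5-methyl-3-(triisopropylsilyloxy)tetrahydrofuran | C[C@@H]1C[C@@H](O[Si](C(C)C)(C(C)C)C(C)C)[C@H](C#C)O1
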